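**Retrosynthetic overview**
1. Target ⇐ C2 acetylation, reduction of the C2 and C7 ketones with lactonisation (sets C2, C7), and C6 α-chlorination of a (3Z)-5-methylidenecyclodec-3-ene-2,7-dione that already carries 8-OH, 9-OAc, the C17 ester and the C12 propanoate.
2. Ten-membered ring ⇐ four-atom ring expansion of a trans-fused cyclohexane α-ketol: Pd-mediated β-acyl elimination cuts C2–C7, and the (Z)-iododienyl arm (C3–C6) on C7 is joined to the acyl carbon C2.
3. α-Ketol ⇐ indium allylation at C7 of a bicyclic ketone; its six-membered ring by Dieckmann closure (C8→C9); C8 by diketone alkylation then hydroxylation; C9 by hydride.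
4. Ring C ⇐ catalytic asymmetric exo-Diels–Alder of a 2-silyloxypentadiene with methyl (E)-3-formylcrotonate (sets C1, C10, C11).
5. Ring order: cyclohexene (ring C) → auxiliary six-membered ring → ten-membered ring by ring expansion → γ-lactone last.

Assumption: locants C1–C20 are the briarane numbers of the target (C1 quaternary fusion carbon, C2–C9 the rest of the ten-membered ring, C10 the other fusion carbon, C11–C14 the cyclohexene, C15 = Me on C1, C16 = exocyclic CH2, C17/C18/C19 = lactone CH, its Me and C=O, C20 = Me on C11); C2 in 8–11, 13–16, 23–27 and C7 in 23–28 are carried as inconsequential epimers (both centres are erased later) and are written without a stereo label.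

Step 1
Reactants: 1 methyl 3-methylbut-2-enoate
Product: 2 methyl (2E)-3-methyl-4-oxobut-2-enoate
Conditions: SeO2, 1,4-dioxane, reflux
Reagents that add atoms: selenium dioxide, O=[Se]=O
Why: Riley allylic oxidation of the methyl group trans to the ester gives the (E)-enal; no stereocentre is formed.

Step 2
Reactants: 3 pent-1-en-3-one
Product: 4 (3Z)-3-(triisopropylsilyloxy)penta-1,3-diene
Conditions: TIPSOTf, Et3N, Et2O, 0 °C
Reagents that add atoms: triisopropylsilyl triflate, CC(C)[Si](C(C)C)(C(C)C)OS(=O)(=O)C(F)(F)F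
Why: Soft enolisation and O-silylation toward the ethyl group gives the Z-dienol ether (methyl trans to the vinyl group), the diene needed for the cycloaddition.

Step 3
Reactants: 2 methyl (2E)-3-methyl-4-oxobut-2-enoate; 4 (3Z)-3-(triisopropylsilyloxy)penta-1,3-diene
Product: 5 Diels–Alder adduct (formyl ester cyclohexene)
Conditions: (R)-o-tolyl-CBS-oxazaborolidine·HNTf2 (10 mol %), CH2Cl2, −78 °C
Reagents that add atoms: none
Why: Catalytic asymmetric Diels–Alder reaction; the formyl-activated β-carbon (C10) bonds to the nucleophilic diene terminus (para rule), the E-dienophile puts C15-Me cis to CO2Me, the exo-CHO/endo-CO2Me transition state typical of α-branched enals puts the outside methyl (C20) cis to the ester, and the catalyst fixes the absolute configuration of C1, C10 and C11.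

Step 4
Reactants: 5 Diels–Alder adduct; 6 methoxyethene
Product: 9 α-hydroxy methyl ketone (C2 epimers), via 1-methoxyvinyllithium 7 (not isolated), via methoxyvinyl carbinol 8 (not isolated)
Conditions: 6, t-BuLi, THF, −78 → 0 °C; 5, −78 °C; then 0.1 M HCl, THF, 0 °C
Reagents that add atoms: water, O
Why: 1,2-Addition of the acetyl-anion equivalent to the aldehyde (ester untouched at −78 °C), then mild hydrolysis of the methyl enol ether, which the hindered TIPS enol ether survives; the C2 carbinol mixture is erased in step 19.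

Step 5
Reactants: 9 α-hydroxy methyl ketone
Product: 10 TES ether
Conditions: TESOTf, 2,6-lutidine, CH2Cl2, −78 °C
Reagents that add atoms: triethylsilyl triflate, CC[Si](CC)(CC)OS(=O)(=O)C(F)(F)F
Why: Silylation blocks α-ketol isomerisation in the base steps and later keeps hydride away from C7.

Step 6
Reactants: 10 TES ether
Product: 11 bicyclic 1,3-dione
Conditions: KHMDS (2.2 equiv), THF, −78 → 0 °C; aq. NH4Cl
Reagents that add atoms: none
Why: Dieckmann-type Claisen condensation; the methyl-ketone enolate (C8) acylates on the C9 ester, and the trans arrangement of the two arms on ring C gives a trans-fused six-membered dione.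

Step 7
Reactants: 11 bicyclic 1,3-dione; 12 methyl (2R)-2-chloropropanoate
Product: 13 C8-alkylated dione
Conditions: Cs2CO3, DMF, 50 °C
Reagents that add atoms: none
Why: C-alkylation of the soft diketonate by SN2 with inversion on the α-chloro ester sets C17 (R); C8 stays enolisable.

Step 8
Reactants: 13 C8-alkylated dione
Product: 14 8-hydroxy dione
Conditions: KHMDS, THF, −78 °C; 2-(phenylsulfonyl)-3-phenyloxaziridine
Reagents that add atoms: Davis oxaziridine, O=S(=O)(c1ccccc1)N1OC1c1ccccc1
Why: Davis enolate hydroxylation; stereoelectronically preferred axial attack on the diketonate puts OH axial (trans to the angular C15 methyl) and the propanoate arm equatorial, setting C8, and the neutral silyl enol ether does not react.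

Step 9
Reactants: 14 8-hydroxy dione
Product: 16 9-acetate, via 8,9-diol 15 (not isolated)
Conditions: NaBH4, MeOH/CH2Cl2, −78 °C; evaporate; Ac2O, DMAP, pyridine, 0 °C
Reagents that add atoms: acetic anhydride, CC(=O)OC(C)=O
Why: Borohydride attacks the less hindered C9 carbonyl (C7 is shielded by the OTES carbon) from the face opposite the axial C15 methyl (as 6-oxo steroids give 6β-ols), giving the axial 9-alcohol, which is acetylated in the same flask before it can lactonise onto the ester.

Step 10
Reactants: 17 2-bromoprop-2-en-1-ol; 18 ethynyl(trimethyl)silane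
Product: 19 2-methylidene-4-(trimethylsilyl)but-3-yn-1-ol
Conditions: PdCl2(PPh3)2, CuI, i-Pr2NH, THF, rt
Reagents that add atoms: none
Why: Sonogashira coupling of the vinyl bromide with the silyl alkyne.

Step 11
Reactants: 19 2-methylidene-4-(trimethylsilyl)but-3-yn-1-ol
Product: 20 4-iodo-2-methylidenebut-3-yn-1-ol
Conditions: NIS, AgNO3 (cat.), DMF, rt, dark
Reagents that add atoms: N-iodosuccinimide, O=C1CCC(=O)N1I
Why: Silver-catalysed iododesilylation of the alkynylsilane.

Step 12
Reactants: 20 4-iodo-2-methylidenebut-3-yn-1-ol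
Product: 21 (3Z)-4-iodo-2-methylidenebut-3-en-1-ol
Conditions: 2-nitrobenzenesulfonyl hydrazide, Et3N, THF/i-PrOH, rt
Reagents that add atoms: none
Why: Diimide cis-semireduction of the iodoalkyne gives the (Z)-vinyl iodide; the 1,1-disubstituted alkene reacts more slowly.

Step 13
Reactants: 21 (3Z)-4-iodo-2-methylidenebut-3-en-1-ol
Product: 22 (1Z)-3-(bromomethyl)-1-iodobuta-1,3-diene
Conditions: CBr4, PPh3, CH2Cl2, 0 °C
Reagents that add atoms: carbon tetrabromide, BrC(Br)(Br)Br
Why: Appel bromination of the primary allylic alcohol.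

Step 14
Reactants: 16 9-acetate; 22 (1Z)-3-(bromomethyl)-1-iodobuta-1,3-diene
Product: 23 C7 tertiary homoallylic alcohol
Conditions: In powder, THF/H2O (3:1), rt
Reagents that add atoms: none
Why: Barbier allylation of the only ketone (C7), activated by chelation to the 8-OH; both allyl termini are CH2, so there is no regiochemical issue, the vinyl iodide is inert, and the new C7 configuration is inconsequential.

Step 15
Reactants: 23 C7 tertiary homoallylic alcohol
Product: 24 cyclohexenone
Conditions: IBX·4-methoxypyridine N-oxide, DMSO, rt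
Reagents that add atoms: none
Why: IBX dehydrogenation of the silyl enol ether gives the C12 enone with the C13=C14 double bond, without the Pd(0) that a Saegusa oxidation would generate in the presence of the vinyl iodide.

Step 16
Reactants: 24 cyclohexenone
Product: 25 12β-allylic alcohol
Conditions: NaBH4, CeCl3·7H2O, MeOH, −78 °C
Reagents that add atoms: none
Why: Luche 1,2-reduction of the only ketone; hydride enters anti to the axial C20 methyl on the neighbouring carbon, giving the alcohol cis to C20 (the C12 epimer of the target).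

Step 17
Reactants: 25 12β-allylic alcohol
Product: 26 12α-propanoate
Conditions: EtCO2H, PPh3, DIAD, toluene, 0 °C → rt
Reagents that add atoms: propanoic acid, CCC(O)=O
Why: Mitsunobu esterification with SN2 inversion from the open α-face gives the C12 configuration of the target; SN2′ attack at C14 is blocked by the quaternary C1 and the tertiary alcohols do not react.

Step 18
Reactants: 26 12α-propanoate
Product: 27 C2 alcohol
Conditions: HF·pyridine, pyridine, THF, 0 °C
Reagents that add atoms: none
Why: Buffered fluoride cleaves the TES ether; esters and the vinyl iodide are stable.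

Step 19
Reactants: 27 C2 alcohol
Product: 28 C2 ketone (tertiary α-ketol)
Conditions: Dess–Martin periodinane, NaHCO3, CH2Cl2, 0 °C
Reagents that add atoms: none
Why: Dess–Martin oxidation of the only secondary alcohol erases the C2 epimer mixture and gives the α-ketol for the ring expansion.

Step 20
Reactants: 28 C2 ketone (tertiary α-ketol)
Product: 29 ring-expanded cyclodecadienedione
Conditions: Pd(OAc)2 (10 mol %), P(t-Bu)3·HBF4 (20 mol %), Cs2CO3, toluene, 80 °C, 5 mM
Reagents that add atoms: none
Why: Proposed new method: Pd(0) inserts into the (Z)-vinyl iodide, the C7 alkoxide binds Pd (seven-membered palladacycle), β-acyl elimination cuts the C2–C7 bond to give the C7 ketone and an acyl–Pd–vinyl species, and reductive elimination forms C2–C3 with retention of the Z geometry, a net four-atom ring expansion (6 → 10); the closest known reactions are Pd-catalysed β-carbon elimination/arylation of tertiary alcohols, retro-allylation of homoallyl alcohols and ring-opening cross-coupling of cyclobutanols.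

Step 21
Reactants: 29 ring-expanded cyclodecadienedione
Product: 30 6-chloro dione
Conditions: LiHMDS (2.2 equiv), THF, −78 °C; NCS, −78 °C; AcOH quench
Reagents that add atoms: N-chlorosuccinimide, O=C1CCC(=O)N1Cl
Why: C6 is the only enolisable ketone position (C8 is quaternary, C2 is flanked by C1 and sp2 C3); the kinetic lithium dienolate is chlorinated at the α-carbon from the outer face of the ring, setting C6, and the cold acidic quench keeps the exocyclic methylene out of conjugation.

Step 22
Reactants: 30 6-chloro dione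
Product: 32 lactone alcohol, via 2,7-diol ester 31 (not isolated)
Conditions: NaBH4, CeCl3·7H2O, MeOH/THF, −78 → −40 °C; AcOH; PPTS (cat.), CH2Cl2, rt
Reagents that add atoms: none
Why: Luche reduction of both ketones; the Ce(III)-chelated C7 carbonyl (to 8-OH) is attacked from the ring periphery to give the 7-O cis to 8-OH, the C2 dienone is reduced 1,2 from the outer face, and acid-catalysed lactonisation of the 7-OH onto the C19 ester closes the γ-lactone without epoxide formation from the chlorohydrin.

Step 23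
Reactants: 32 lactone alcohol
Product: 33 CNP0305105.1
Conditions: Ac2O, DMAP (cat.), pyridine, 0 °C
Reagents that add atoms: acetic anhydride, CC(=O)OC(C)=O
Why: Acylation of the secondary allylic 2-OH; the tertiary 8-OH does not react under these conditions.

**Compound list**
1 | methyl 3-methylbut-2-enoate | CC(C)=CC(=O)OC | starting material
2 | methyl (2E)-3-methyl-4-oxobut-2-enoate | O=C/C(C)=C/C(=O)OC | intermediate
3 | pent-1-en-3-one | CCC(=O)C=C | starting material
4 | (3Z)-3-(triisopropylsilyloxy)penta-1,3-diene | C=C/C(=C/C)O[Si](C(C)C)(C(C)C)C(C)C | intermediate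
5 | methyl (1S,2S,6R)-2-formyl-2,6-dimethyl-5-(triisopropylsilyloxy)cyclohex-4-ene-1-carboxylate (ring carbons 1, 2, 6 = C10, C1, C11; CO2Me and both methyls cis) | O=C[C@@]1(C)CC=C(O[Si](C(C)C)(C(C)C)C(C)C)[C@H](C)[C@@H]1C(=O)OC | intermediate
6 | methoxyethene | C=COC | starting material
7 | 1-methoxyvinyllithium | [Li]C(=C)OC | intermediate
8 | methyl 2-(1-hydroxy-2-methoxyprop-2-en-1-yl)-2,6-dimethyl-5-(triisopropylsilyloxy)cyclohex-4-ene-1-carboxylate (ring as in 5, carbinol epimers) | C=C(OC)C(O)[C@@]1(C)CC=C(O[Si](C(C)C)(C(C)C)C(C)C)[C@H](C)[C@@H]1C(=O)OC | intermediate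
9 | methyl 2-(1-hydroxy-2-oxopropyl)-2,6-dimethyl-5-(triisopropylsilyloxy)cyclohex-4-ene-1-carboxylate (ring as in 5, C2 epimers) | CC(=O)C(O)[C@@]1(C)CC=C(O[Si](C(C)C)(C(C)C)C(C)C)[C@H](C)[C@@H]1C(=O)OC | intermediate
10 | triethylsilyl ether of 9 | CC(=O)C(O[Si](CC)(CC)CC)[C@@]1(C)CC=C(O[Si](C(C)C)(C(C)C)C(C)C)[C@H](C)[C@@H]1C(=O)OC | intermediate
11 | trans-fused 4a,8-dimethyl-4-(triethylsilyloxy)-7-(triisopropylsilyloxy)-4a,5,8,8a-tetrahydronaphthalene-1,3(2H,4H)-dione (C9 and C7 ketones, C8 = CH2; ring C centres as in 5) | O=C1CC(=O)C(O[Si](CC)(CC)CC)[C@@]2(C)CC=C(O[Si](C(C)C)(C(C)C)C(C)C)[C@H](C)[C@@H]21 | intermediate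
12 | methyl (2R)-2-chloropropanoate | C[C@@H](Cl)C(=O)OC | starting material
13 | 11 bearing at C8 the (2R)-1-methoxy-1-oxopropan-2-yl group (C17 R) | O=C1C([C@@H](C)C(=O)OC)C(=O)C(O[Si](CC)(CC)CC)[C@@]2(C)CC=C(O[Si](C(C)C)(C(C)C)C(C)C)[C@H](C)[C@@H]21 | intermediate
14 | 8-hydroxy derivative of 13 (8-OH axial, trans to the angular C15 methyl) | O=C1[C@](O)([C@@H](C)C(=O)OC)C(=O)C(O[Si](CC)(CC)CC)[C@@]2(C)CC=C(O[Si](C(C)C)(C(C)C)C(C)C)[C@H](C)[C@@H]21 | intermediate
15 | 9-alcohol of 14 (9-OH axial, cis to C15 methyl, trans to 8-OH) | O[C@@H]1[C@](O)([C@@H](C)C(=O)OC)C(=O)C(O[Si](CC)(CC)CC)[C@@]2(C)CC=C(O[Si](C(C)C)(C(C)C)C(C)C)[C@H](C)[C@@H]21 | intermediate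
16 | 9-acetate of 15 (C7 ketone) | CC(=O)O[C@@H]1[C@](O)([C@@H](C)C(=O)OC)C(=O)C(O[Si](CC)(CC)CC)[C@@]2(C)CC=C(O[Si](C(C)C)(C(C)C)C(C)C)[C@H](C)[C@@H]21 | intermediate
17 | 2-bromoprop-2-en-1-ol | OCC(Br)=C | starting material
18 | ethynyl(trimethyl)silane | C#C[Si](C)(C)C | starting material
19 | 2-methylidene-4-(trimethylsilyl)but-3-yn-1-ol | OCC(=C)C#C[Si](C)(C)C | intermediate
20 | 4-iodo-2-methylidenebut-3-yn-1-ol | OCC(=C)C#CI | intermediate
21 | (3Z)-4-iodo-2-methylidenebut-3-en-1-ol | OCC(=C)/C=C\I | intermediate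
22 | (1Z)-3-(bromomethyl)-1-iodobuta-1,3-diene | BrCC(=C)/C=C\I | intermediate
23 | 16 allylated at C7: 7-hydroxy-7-[(3Z)-4-iodo-2-methylidenebut-3-en-1-yl] (C7 configuration open) | CC(=O)O[C@@H]1[C@](O)([C@@H](C)C(=O)OC)C(O)(CC(=C)/C=C\I)C(O[Si](CC)(CC)CC)[C@@]2(C)CC=C(O[Si](C(C)C)(C(C)C)C(C)C)[C@H](C)[C@@H]21 | intermediate
24 | cyclohexenone from 23 (C12=O, C13=C14) | CC(=O)O[C@@H]1[C@](O)([C@@H](C)C(=O)OC)C(O)(CC(=C)/C=C\I)C(O[Si](CC)(CC)CC)[C@@]2(C)C=CC(=O)[C@H](C)[C@@H]21 | intermediate
25 | 12β-allylic alcohol (OH cis to C20 methyl) | CC(=O)O[C@@H]1[C@](O)([C@@H](C)C(=O)OC)C(O)(CC(=C)/C=C\I)C(O[Si](CC)(CC)CC)[C@@]2(C)C=C[C@H](O)[C@H](C)[C@@H]21 | intermediate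
26 | 12α-propanoate (C12 as in the target) | CC(=O)O[C@@H]1[C@](O)([C@@H](C)C(=O)OC)C(O)(CC(=C)/C=C\I)C(O[Si](CC)(CC)CC)[C@@]2(C)C=C[C@@H](OC(=O)CC)[C@H](C)[C@@H]21 | intermediate
27 | C2 alcohol (TES removed) | CC(=O)O[C@@H]1[C@](O)([C@@H](C)C(=O)OC)C(O)(CC(=C)/C=C\I)C(O)[C@@]2(C)C=C[C@@H](OC(=O)CC)[C@H](C)[C@@H]21 | intermediate
28 | C2 ketone, tertiary α-ketol at C7 | CC(=O)O[C@@H]1[C@](O)([C@@H](C)C(=O)OC)C(O)(CC(=C)/C=C\I)C(=O)[C@@]2(C)C=C[C@@H](OC(=O)CC)[C@H](C)[C@@H]21 | intermediate
29 | methyl (2R)-2-[(3Z)-9-acetoxy-8-hydroxy-1,11-dimethyl-5-methylidene-2,7-dioxo-12-(propanoyloxy)bicyclo[8.4.0]tetradeca-3,13-dien-8-yl]propanoate (briarane locants) | C=C1/C=C\C(=O)[C@@]2(C)C=C[C@@H](OC(=O)CC)[C@H](C)[C@@H]2[C@H](OC(C)=O)[C@](O)([C@@H](C)C(=O)OC)C(=O)C1 | intermediate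
30 | (6S)-6-chloro derivative of 29 | C=C1/C=C\C(=O)[C@@]2(C)C=C[C@@H](OC(=O)CC)[C@H](C)[C@@H]2[C@H](OC(C)=O)[C@](O)([C@@H](C)C(=O)OC)C(=O)[C@H]1Cl | intermediate
31 | 2,7-diol methyl ester from 30 | C=C1/C=C\[C@H](O)[C@@]2(C)C=C[C@@H](OC(=O)CC)[C@H](C)[C@@H]2[C@H](OC(C)=O)[C@](O)([C@@H](C)C(=O)OC)[C@@H](O)[C@H]1Cl | intermediate
32 | 2-O-deacetyl target (7,8-fused γ-lactone, free 2-OH and 8-OH) | C=C1/C=C\[C@H](O)[C@@]2(C)C=C[C@@H](OC(=O)CC)[C@H](C)[C@@H]2[C@H](OC(C)=O)[C@]2(O)[C@@H](C)C(=O)O[C@H]2[C@H]1Cl | intermediate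
33 | CNP0305105.1: 2,9-diacetoxy-6-chloro-8-hydroxy-12-propanoyloxybriara-3(Z),5(16),13-trien-18,7-olide | C=C1/C=C\[C@H](OC(C)=O)[C@@]2(C)C=C[C@@H](OC(=O)CC)[C@H](C)[C@@H]2[C@H](OC(C)=O)[C@]2(O)[C@@H](C)C(=O)O[C@H]2[C@H]1Cl | target

**Totals and risks**
Total step count: 23 (19 on the main line, 4 for reagent 22). Longest linear sequence: 18 steps (1, 3–9, 14–23, from methyl 3-methylbut-2-enoate).

Step 20, the proposed Pd-mediated ring expansion, is the most uncertain: retro-allylation at C6–C7 or base-induced α-ketol shift could compete with β-acyl elimination. The fallback sets out from 28 and uses known chemistry: intramolecular Nozaki–Hiyama–Kishi addition of the vinyl iodide to the C2 ketone (CrCl2, cat. NiCl2, DMSO) gives the tricyclic ring-fusion cis-diol F1, and Criegee glycol cleavage (Pb(OAc)4, K2CO3, benzene, 0 °C) cuts the same C2–C7 bond; the trans-diaxial C7/C8 diol is not expected to be cleaved. It rejoins the route at 29.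

Step 21 can fail through γ-chlorination, double-bond migration into conjugation, or the wrong face at C6. The fallback sets out from 29: the same lithium dienolate is hydroxylated with the Davis oxaziridine to the 6-hydroxy ketone F2 (oxygen on the face an electrophile prefers), and Appel chlorination (PPh3, CCl4, MeCN) displaces it with inversion. It rejoins the route at 30.

Step 22 creates two carbinol centres on a flexible ring, and the C2 face selectivity is the weaker argument; polar Felkin control by the C6–Cl bond also opposes the chelation model at C7. The fallback sets out from 30: the reduction is run as in step 22 and, if the 2-epimeric lactone alcohol F3 is what forms, a Mitsunobu reaction with acetic acid (PPh3, DIAD, toluene) inverts C2 and installs the acetate in one operation. It rejoins the route at 33.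

Further compounds
F1 | step 20 | tricyclic C2,C7-diol from NHK closure of 28 (ring C2–C3=C4–C5(=CH2)–C6–C7 fused on the C2–C7 bond) | CC(=O)O[C@@H]1[C@](O)([C@@H](C)C(=O)OC)C2(O)CC(=C)C=CC2(O)[C@@]3(C)C=C[C@@H](OC(=O)CC)[C@H](C)[C@@H]31
F2 | step 21 | 6-hydroxy analogue of 30 with the opposite configuration at C6 | C=C1/C=C\C(=O)[C@@]2(C)C=C[C@@H](OC(=O)CC)[C@H](C)[C@@H]2[C@H](OC(C)=O)[C@](O)([C@@H](C)C(=O)OC)C(=O)[C@@H]1O
F3 | step 22 | 2-epimer of 32 | C=C1/C=C\[C@@H](O)[C@@]2(C)C=C[C@@H](OC(=O)CC)[C@H](C)[C@@H]2[C@H](OC(C)=O)[C@]2(O)[C@@H](C)C(=O)O[C@H]2[C@H]1Cl
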